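**Retrosynthetic overview**
1. Target ⇐ methanol oxa-Michael / transannular Michael on an 11-membered E-enone (C9–O and C8–C16; the cyclopentane and cyclooctane rings close last).
2. That enone ⇐ epoxidation of C11=C12 and demethylative epoxide opening by the tetronate oxygen (C12–O–C16 bridge, 2-oxabicyclo[2.2.2]octane).
3. ⇐ intramolecular Diels–Alder macrocyclisation of a 3-acyl-5-methylene methyl tetronate bearing an E,E,E-trienone (C10–C15 and C13–C14; cyclohexene, spiro centre and 11-membered ring in one step).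
4. ⇐ C5 methylenation, Mukaiyama aldol condensation with (2E,4E)-4-methylhexa-2,4-dienal (C8=C9), and acylation of lithiated methyl tetronate by a γ-lactone (C2–C3).
5. Lactone ⇐ carbene-catalysed asymmetric homoenolate annulation of methacrolein with butane-2,3-dione (C5–C6; C4 and C6 stereocentres, the only source of absolute configuration).

Assumption: late intermediates are numbered like the abyssomicin skeleton (C1 lactone carbonyl, C2, C3 acyl/enol carbon, C4–C9 chain, C10–C15 carbocycle, C16 the carbon between the ether O and C2); descriptors are CIP descriptors of each structure as written in its SMILES.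

**Route**

Step 1
Reactants: 1 methacrolein (2-methylprop-2-enal); 2 butane-2,3-dione
Product: 3 (3S,5S)-5-acetyl-3,5-dimethyloxolan-2-one
Conditions: cis-2-mesityl-5a,10b-dihydro-4H,6H-indeno[2,1-b][1,2,4]triazolo[4,3-d][1,4]oxazin-2-ium chloride (10 mol %; whichever antipode gives the (3S,5S) product, chosen from the observed sense), i-Pr2NEt (20 mol %), 4 Å MS, toluene, 0 °C, slow addition of 1
Reagents that add atoms: none
Why: Proposed new method: the carbene adds to 1 to give a Breslow intermediate whose unhindered β-carbon (homoenolate) attacks one carbonyl of the activated 1,2-dione 2 on the face left open by the aminoindane wall (sets C5), the azolium enol is then C-protonated under catalyst control (sets C3; any 3-epimer is separated and re-equilibrated with DBU) and the tertiary alkoxide lactonises to release the carbene; the closest known reaction type is the carbene-catalysed homoenolate [3+2] annulation of β-aryl enals with isatins, α-keto esters and cyclic 1,2-diones, not yet shown for an α-branched, β-unsubstituted enal with an acyclic aliphatic dione.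

Step 2
Reactants: 4 (E)-2-methylbut-2-enal (tiglic aldehyde); 5 (triphenylphosphoranylidene)acetaldehyde
Product: 6 (2E,4E)-4-methylhexa-2,4-dienal
Conditions: toluene, 80 °C (4 in 1.5-fold excess)
Reagents that add atoms: none
Why: Wittig olefination with a stabilised ylide gives the new double bond E, and the excess of 4 suppresses a second homologation.

Step 3
Reactants: 3 (3S,5S)-5-acetyl-3,5-dimethyloxolan-2-one
Product: 7 (3S,5S)-5-[1-(tert-butyldimethylsilyloxy)ethenyl]-3,5-dimethyloxolan-2-one
Conditions: TBSOTf, Et3N, CH2Cl2, 0 °C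
Reagents that add atoms: tert-butyldimethylsilyl trifluoromethanesulfonate, CC(C)(C)[Si](C)(C)OS(=O)(=O)C(F)(F)F
Why: Soft enolisation/O-silylation of the ketone, which can enolise only toward its methyl group (the other α-carbon is quaternary), masks the ketone and stores the C8 nucleophile while the lactone is untouched.

Step 4
Reactants: 7 (3S,5S)-5-[1-(tert-butyldimethylsilyloxy)ethenyl]-3,5-dimethyloxolan-2-one; 8 4-methoxyfuran-2(5H)-one (methyl tetronate)
Product: 10 3-[(2S,4S)-5-(tert-butyldimethylsilyloxy)-4-hydroxy-2,4-dimethylhex-5-enoyl]-4-methoxyfuran-2(5H)-one, via 3-lithio-4-methoxyfuran-2(5H)-one 9 (not isolated)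
Conditions: 8, LiN(i-Pr)2, THF, −78 °C; then 7, −78 °C; AcOH quench at −78 °C
Reagents that add atoms: none
Why: Acyl substitution of the lactone by the C3-lithiated tetronate (the standard nucleophile for 3-acyl tetronates) stops at the lithium lactolate, so no second addition occurs, and the C2–C3 ketone is released only on quench, which protects the adjacent methyl stereocentre.

Step 5
Reactants: 10 3-[(2S,4S)-5-(tert-butyldimethylsilyloxy)-4-hydroxy-2,4-dimethylhex-5-enoyl]-4-methoxyfuran-2(5H)-one; 6 (2E,4E)-4-methylhexa-2,4-dienal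
Product: 12 3-[(2S,4S,6E,8E,10E)-4-hydroxy-2,4,10-trimethyl-5-oxododeca-6,8,10-trienoyl]-4-methoxyfuran-2(5H)-one, via β-hydroxy ketone aldol adduct 11 (not isolated)
Conditions: BF3·OEt2, CH2Cl2, −78 °C; aqueous work-up; then MsCl, Et3N, CH2Cl2, 0 °C to rt
Reagents that add atoms: none
Why: Mukaiyama aldol addition of the enol silane to the aldehyde needs no base (the acidic tetronate CH2 and the α-methyl stereocentre are spared), and mesylation/E1cB elimination of the dienylic alcohol gives the conjugated E-enone.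

Step 6
Reactants: 12 3-[(2S,4S,6E,8E,10E)-4-hydroxy-2,4,10-trimethyl-5-oxododeca-6,8,10-trienoyl]-4-methoxyfuran-2(5H)-one
Product: 15 3-[(2S,4S,6E,8E,10E)-4-hydroxy-2,4,10-trimethyl-5-oxododeca-6,8,10-trienoyl]-4-methoxy-5-methylidenefuran-2(5H)-one, via Mannich base 13 (not isolated), via trimethylammonium iodide 14 (not isolated)
Conditions: LiN(SiMe3)2 (2.1 equiv), THF, −78 °C, then CH2=NMe2+ I−; AcOH quench; then MeI, CH2Cl2, rt; then aq NaHCO3
Reagents that add atoms: Eschenmoser's salt (N,N-dimethylmethyleneiminium iodide), C=[N+](C)C.[I-]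
Why: The ring CH2 of the 3-acyl tetronate is the most acidic C–H (its anion is a 2-oxidofuran), so Mannich aminomethylation occurs there, and quaternisation followed by E1cB loss of trimethylamine unveils the exocyclic methylene dienophile without touching a stereocentre.

Step 7
Reactants: 15 3-[(2S,4S,6E,8E,10E)-4-hydroxy-2,4,10-trimethyl-5-oxododeca-6,8,10-trienoyl]-4-methoxy-5-methylidenefuran-2(5H)-one
Product: 16 (4S,6S,8E,10S,13S,15S)-6-hydroxy-16-methoxy spirotetronate macrocycle (cyclohex-11-ene spiro at C15 to the 4-methoxybutenolide; 11-membered ring through C3 ketone and C7 enone)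
Conditions: La(OTf)3 (10 mol %), BHT, toluene (1 mM), 100 °C
Reagents that add atoms: none
Why: Intramolecular Diels–Alder macrocyclisation as used for the parent C-type abyssomicin: the E,E-diene and the tether fix the relative configuration of C10, C13 and C15 (C16 endo), and the diene face is chosen by the C4/C6 stereocentres through the macrocyclic transition state.

Step 8
Reactants: 16 (4S,6S,8E,10S,13S,15S)-6-hydroxy-16-methoxy spirotetronate macrocycle
Product: 17 (4S,6S,8E,10S,11S,12R,13S,15S)-11,12-epoxide of 16 (oxirane on the face opposite to C16)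
Conditions: dimethyldioxirane, acetone, 0 °C
Reagents that add atoms: dimethyldioxirane, CC1(C)OO1
Why: The electrophilic dioxirane epoxidises only the electron-rich trisubstituted C11=C12 alkene (enone and push-pull tetronate alkene are inert), from the face not shielded by C9, the C13 methyl and C16.

Step 9
Reactants: 17 (4S,6S,8E,10S,11S,12R,13S,15S)-11,12-epoxide of 16
Product: 19 (4S,6S,8E,10S,11S,12S,13S,15S)-6,11-dihydroxy C-type abyssomicin enone (C12–O–C16 ether bridge; C3 and C7 ketones), via demethylated epoxy tetronic acid 18 (not isolated)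
Conditions: LiCl, p-TsOH·H2O, MeCN, 50 °C
Reagents that add atoms: none
Why: Chloride cleaves the vinylogous methyl ester by SN2 at the methyl group, and the freed tetronate oxygen opens the protonated epoxide at the tertiary C12 with inversion (6-membered ring closure), which sets C12 and leaves the C11 alcohol trans to the ether.

Step 10
Reactants: 19 (4S,6S,8E,10S,11S,12S,13S,15S)-6,11-dihydroxy C-type abyssomicin enone
Product: 20 target CNP0073200.1 (4S,6S,8R,9S,10R,11S,12S,13S,15S,16R)
Conditions: NaOMe (1.1 equiv), MeOH, −20 to 0 °C; then AcOH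
Reagents that add atoms: methanol, CO; sodium methoxide, [Na+].C[O-]
Why: Oxa-Michael addition of methoxide to C9 on the outer face of the E-enone, then transannular Michael addition of the C8 enolate to C16 of the alkoxybutenolide on the inner face (net anti addition), closes the cyclopentane and the cyclooctane cis-fused, sets C9, C8 and C16 under control of the rigid macrocycle and ends at the stabilised acyl-lactone enol; this is the cascade that converts C-type abyssomicins into 9-alkoxy D-type congeners.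

**Compound list**
1 | methacrolein (2-methylprop-2-enal) | C=C(C)C=O | starting material
2 | butane-2,3-dione | CC(=O)C(C)=O | starting material
3 | (3S,5S)-5-acetyl-3,5-dimethyloxolan-2-one | O=C1[C@@H](C)C[C@](C)(O1)C(C)=O | intermediate
4 | (E)-2-methylbut-2-enal | C/C=C(\C)C=O | starting material
5 | (triphenylphosphoranylidene)acetaldehyde | O=CC=P(c1ccccc1)(c1ccccc1)c1ccccc1 | starting material
6 | (2E,4E)-4-methylhexa-2,4-dienal | C/C=C(C)/C=C/C=O | intermediate
7 | (3S,5S)-5-[1-(tert-butyldimethylsilyloxy)ethenyl]-3,5-dimethyloxolan-2-one | O=C1[C@@H](C)C[C@](C)(O1)C(=C)O[Si](C)(C)C(C)(C)C | intermediate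
8 | 4-methoxyfuran-2(5H)-one | COC1=CC(=O)OC1 | starting material
9 | 3-lithio-4-methoxyfuran-2(5H)-one | [Li]C1=C(OC)COC1=O | intermediate
10 | 3-[(2S,4S)-5-(tert-butyldimethylsilyloxy)-4-hydroxy-2,4-dimethylhex-5-enoyl]-4-methoxyfuran-2(5H)-one | COC1=C(C(=O)[C@@H](C)C[C@](C)(O)C(=C)O[Si](C)(C)C(C)(C)C)C(=O)OC1 | intermediate
11 | 3-[(2S,4S,8E,10E)-4,7-dihydroxy-2,4,10-trimethyl-5-oxododeca-8,10-dienoyl]-4-methoxyfuran-2(5H)-one (both C7 epimers) | COC1=C(C(=O)[C@@H](C)C[C@](C)(O)C(=O)CC(O)/C=C/C(C)=C/C)C(=O)OC1 | intermediate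
12 | 3-[(2S,4S,6E,8E,10E)-4-hydroxy-2,4,10-trimethyl-5-oxododeca-6,8,10-trienoyl]-4-methoxyfuran-2(5H)-one | COC1=C(C(=O)[C@@H](C)C[C@](C)(O)C(=O)/C=C/C=C/C(C)=C/C)C(=O)OC1 | intermediate
13 | 5-[(dimethylamino)methyl] derivative of 12 (both C5 epimers) | CN(C)CC1OC(=O)C(C(=O)[C@@H](C)C[C@](C)(O)C(=O)/C=C/C=C/C(C)=C/C)=C1OC | intermediate
14 | N-methyl quaternary ammonium iodide of 13 | C[N+](C)(C)CC1OC(=O)C(C(=O)[C@@H](C)C[C@](C)(O)C(=O)/C=C/C=C/C(C)=C/C)=C1OC.[I-] | intermediate
15 | 3-[(2S,4S,6E,8E,10E)-4-hydroxy-2,4,10-trimethyl-5-oxododeca-6,8,10-trienoyl]-4-methoxy-5-methylidenefuran-2(5H)-one | C=C1OC(=O)C(C(=O)[C@@H](C)C[C@](C)(O)C(=O)/C=C/C=C/C(C)=C/C)=C1OC | intermediate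
16 | (4S,6S,8E,10S,13S,15S)-6-hydroxy-16-methoxy spirotetronate macrocycle (Diels–Alder adduct) | C[C@H]1C[C@](C)(O)C(=O)/C=C/[C@H]2C=C(C)[C@@H](C)C[C@]23OC(=O)C(C1=O)=C3OC | intermediate
17 | (4S,6S,8E,10S,11S,12R,13S,15S)-11,12-epoxide of 16 | C[C@H]1C[C@](C)(O)C(=O)/C=C/[C@H]2[C@@H]4O[C@]4(C)[C@@H](C)C[C@]23OC(=O)C(C1=O)=C3OC | intermediate
18 | 16-O-demethyl epoxy tetronic acid from 17 | C[C@H]1C[C@](C)(O)C(=O)/C=C/[C@H]2[C@@H]4O[C@]4(C)[C@@H](C)C[C@]23OC(=O)C(C1=O)=C3O | intermediate
19 | (4S,6S,8E,10S,11S,12S,13S,15S)-6,11-dihydroxy C-type abyssomicin enone with C12–O–C16 ether bridge | C[C@H]1C[C@](C)(O)C(=O)/C=C/[C@H]2[C@H](O)[C@@]3(C)OC4=C(C1=O)C(=O)O[C@@]24C[C@@H]3C | intermediate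
20 | CNP0073200.1 (4S,6S,8R,9S,10R,11S,12S,13S,15S,16R) | CO[C@H]1[C@H]2[C@H](O)[C@@]3(C)O[C@@]45/C(=C(/O)[C@@H](C)C[C@](C)(O)C(=O)[C@H]14)C(=O)O[C@@]25C[C@@H]3C | target

**Totals and risks**
Total step count: 10. Longest linear sequence: 9 steps (1, 3, 4, 5, 6, 7, 8, 9, 10).

The three steps most likely to fail:

Step 1 (the proposed new carbene annulation: benzoin or acetyl-transfer side reactions of 2, or poor control at C3). The fallback uses known chemistry, sets out from 1 and comes back at 3. Addition of MeMgBr to 1 gives racemic 3-methylbut-3-en-2-ol F1, whose stereocentre is erased in the next step. Johnson–Claisen rearrangement with triethyl orthopropionate (cat. propionic acid, 140 °C) gives ethyl (E)-2,4-dimethylhex-4-enoate F2. Shi epoxidation (D-fructose-derived 1,2:4,5-di-O-isopropylidene ketone, KHSO5, K2CO3, MeCN/dimethoxymethane/buffer, 0 °C) sets the first stereocentres without metal and gives ethyl 3-[(2R,3R)-2,3-dimethyloxiran-2-yl]-2-methylpropanoate F3. Camphorsulfonic acid induces 5-exo lactonisation with inversion at the tertiary epoxide carbon to (3RS,5S)-5-[(1R)-1-hydroxyethyl]-3,5-dimethyloxolan-2-one F4. Dess–Martin oxidation gives 3 with its 3-epimer, which is separated and recycled by DBU equilibration.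

Step 4 (the lithiated tetronate may enolise the lactone or add sluggishly). The fallback changes the electrophile to an aldehyde, sets out from 7 and comes back at 10. Reduction of 7 with i-Bu2AlH (toluene, −78 °C) gives (3S,5S)-5-[1-(tert-butyldimethylsilyloxy)ethenyl]-3,5-dimethyloxolan-2-ol F5. Addition of 9 (2.2 equiv) to the open hydroxy-aldehyde form gives 3-[(2S,4S)-5-(tert-butyldimethylsilyloxy)-1,4-dihydroxy-2,4-dimethylhex-5-en-1-yl]-4-methoxyfuran-2(5H)-one F6 (both carbinol epimers). Dess–Martin periodinane buffered with NaHCO3 oxidises only the secondary alcohol and gives 10.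

Step 7 (oligomerisation, or the wrong diene face in the macrocyclic transition state). The fallback gives up the macrocyclising cycloaddition, sets out from 10 (with 6) and comes back at 16. C5 of 10 is methylenated as in step 6 through Mannich base F7 and its methiodide F8 to the 5-methylene enol silane F9. Dienal 6 is converted (HC(OMe)3, cat. pyridinium p-toluenesulfonate, MeOH) into (2E,4E)-1,1-dimethoxy-4-methylhexa-2,4-diene F10. Intermolecular Diels–Alder reaction of F9 with F10 (toluene, 90 °C) gives the spiro cycloadduct F11; regioisomers and the two facial isomers (diastereomers because of the side chain) are separated. TMSOTf-catalysed intramolecular Mukaiyama acetal aldol at high dilution closes the 11-membered ring to the β-methoxy ketone F12. DBU eliminates methanol to give 16.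

Further compounds
F1 | step 1 | 3-methylbut-3-en-2-ol (racemic) | CC(O)C(C)=C
F2 | step 1 | ethyl (E)-2,4-dimethylhex-4-enoate (racemic) | CCOC(=O)C(C)C/C(C)=C/C
F3 | step 1 | ethyl 3-[(2R,3R)-2,3-dimethyloxiran-2-yl]-2-methylpropanoate (both C2 epimers) | CCOC(=O)C(C)C[C@@]1(C)O[C@@H]1C
F4 | step 1 | (3RS,5S)-5-[(1R)-1-hydroxyethyl]-3,5-dimethyloxolan-2-one | O=C1C(C)C[C@](C)(O1)[C@@H](C)O
F5 | step 4 | (3S,5S)-5-[1-(tert-butyldimethylsilyloxy)ethenyl]-3,5-dimethyloxolan-2-ol (both anomers) | OC1[C@@H](C)C[C@](C)(O1)C(=C)O[Si](C)(C)C(C)(C)C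
F6 | step 4 | 3-[(2S,4S)-5-(tert-butyldimethylsilyloxy)-1,4-dihydroxy-2,4-dimethylhex-5-en-1-yl]-4-methoxyfuran-2(5H)-one (both C1 epimers) | COC1=C(C(O)[C@@H](C)C[C@](C)(O)C(=C)O[Si](C)(C)C(C)(C)C)C(=O)OC1
F7 | step 7 | 5-[(dimethylamino)methyl] derivative of 10 (both C5 epimers) | CN(C)CC1OC(=O)C(C(=O)[C@@H](C)C[C@](C)(O)C(=C)O[Si](C)(C)C(C)(C)C)=C1OC
F8 | step 7 | N-methyl quaternary ammonium iodide of F7 | C[N+](C)(C)CC1OC(=O)C(C(=O)[C@@H](C)C[C@](C)(O)C(=C)O[Si](C)(C)C(C)(C)C)=C1OC.[I-]
F9 | step 7 | 3-[(2S,4S)-5-(tert-butyldimethylsilyloxy)-4-hydroxy-2,4-dimethylhex-5-enoyl]-4-methoxy-5-methylidenefuran-2(5H)-one | C=C1OC(=O)C(C(=O)[C@@H](C)C[C@](C)(O)C(=C)O[Si](C)(C)C(C)(C)C)=C1OC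
F10 | step 7 | (2E,4E)-1,1-dimethoxy-4-methylhexa-2,4-diene | C/C=C(C)/C=C/C(OC)OC
F11 | step 7 | (10S,13S,15S)-spiro cycloadduct of F9 and F10 (10-dimethoxymethyl; enol silane side chain on C2) | COC(OC)[C@H]1C=C(C)[C@@H](C)C[C@]12OC(=O)C(C(=O)[C@@H](C)C[C@](C)(O)C(=C)O[Si](C)(C)C(C)(C)C)=C2OC
F12 | step 7 | 8,9-dihydro-9-methoxy derivative of 16 (both C9 epimers) | C[C@H]1C[C@](C)(O)C(=O)CC(OC)[C@H]2C=C(C)[C@@H](C)C[C@]23OC(=O)C(C1=O)=C3OC
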